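## The problem

Target **16** is a 1-aryl-1,2-dihydronaphthalene. A 6,7-dimethoxybenzo ring A is fused at C4a/C8a to ring B, which carries the 4-hydroxy-3-methoxyphenyl group on C1, a hydroxymethyl group on C2, a formyl group on C3 and the C3=C4 double bond (the systematic names below number these atoms 4, 3, 2 and 1). The two adjacent stereocentres, C1 (S) and C2 (R), are trans.

C2 has no acidifying neighbour in any useful precursor, so it must be set in the absolute sense early and can then only be carried. C1 is benzhydrylic and becomes reversibly deprotonable once C4 is a ketone ortho to it on ring A, so C2 can steer C1 under equilibrium control, but not the reverse.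

The fragile features are the enal inside a dihydronaphthalene (aromatisation, conjugate reduction), the free phenol, and the 1,4-related CH2OH and CHO groups, which run on to lactol and butenolide when the oxidation level is adjusted late. The aldehyde is therefore best introduced as an aldehyde while the alcohol stays masked, and the last step must be neither reductive nor oxidative.

The enabling feature is that the two ring A bonds C8a–C1 and C4a–C4 leave neighbouring arene carbons, each flanked by a CH and para to a methoxy group. Both bonds can therefore come from the symmetric 4,5-dimethoxybenzyne. The chain C1–C2–C3–C4 with oxygen on C4 can be stored as a 2-aryl-3-(alkoxymethyl)cyclobutanone in which C1 and C4 are bonded to each other. Insertion of the aryne into that bond forms ring B, and the ketone left on C4 is the handle for the C3 formyl group and the C3=C4 bond.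

## Retrosynthesis

**16 ⇒ 15.** The two O–benzyl bonds are cut. Benzyl is preferred to silyl on the phenol, which would not survive the fluoride of the aryne step, and one reagent can remove both groups. The forward step needs a Lewis acid that cleaves an aryl and a primary alkyl benzyl ether at low temperature and leaves the enal, the ring B alkene and three methyl ethers alone; hydrogenolysis is excluded by the alkene.

**15 ⇒ 14 ⇒ 12.** The C3–CHO bond is cut and C4 is returned to a ketone. Carrying the formyl carbon through the ring-forming step would put a second acidifying group next to C2 and confuse the enolate chemistry of the four-membered ring. A C4 ketone is exactly what the aryne insertion delivers, and it activates the only α-methylene, C3. Tetralone **12** is one carbon simpler and has no competing enolisable site. The forward sequence must formylate C3 and exchange the C4 oxygen for hydrogen with the double bond between them: chloroformylation to **14**, then hydrodechlorination.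

**12 ⇒ 6 + 7.** The bonds C8a–C1 and C4a–C4 are cut together. Cutting only one ring B bond (C1–C2, C4–C4a or C1–C8a) leads to open-chain precursors in which both stereocentres must be controlled without a ring. The double cut removes ring A as commercial aryne precursor **7** and leaves cyclobutanone **6**, whose single decisive stereocentre is β to the carbonyl. The forward reaction must (a) arylate the aryl-bearing α-carbon, (b) close the aryl anion onto the carbonyl before it is protonated, (c) break the bond shared by the two four-membered rings, and (d) finish with C1 trans to C2.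

**6 ⇒ 5 + 2.** The C1–aryl bond is cut. A [2+2] construction of the arylcyclobutanone would need its own solution for absolute configuration. α-Arylation instead starts from a commercial cyclobutanone and lets the stereocentre be set by desymmetrisation. Silyl enol ether **5** and aryl bromide **2** are both simple. The coupling must be mild enough for a strained enol ether and must not open or condense the cyclobutanone.

**5 ⇒ 3, and 2 ⇒ 1.** Cyclobutanone **3** is achiral and commercial. One of its two enantiotopic α-methylene groups must be deprotonated selectively and the enolate trapped on silicon before it self-condenses. This sets the future C2 and is the only absolute stereocontrol in the route. Bromide **2** follows from phenol **1** by benzylation.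

## Roads not taken

**Alternative 1:** The cut is C1–C2. Sulfone **A1**, a (4-hydroxyaryl)(aryl)methyl sulfone whose ring A also carries an (E)-alkylidenesuccinate, would lose sulfinate under a chiral quaternary ammonium phase-transfer catalyst and aqueous KOH to give para-quinone methide **A2**. 1,6-Addition of the C2 dienolate to the exocyclic carbon would close ring B as diester **A3**.

- Merits: both stereocentres are set in the ring-forming step by a catalyst, the phenol needs no protection, and C3=C4 is in place from the start.
- Weak points: the intramolecular addition to a very reactive quinone methide has a fast uncatalysed pathway, so enantiocontrol is uncertain. C2–H of **A3** is α to an ester and allylic, which opens double-bond migration and aromatisation to the naphthalene. The two esters must then be told apart: reduction to the diol and selective oxidation of the allylic alcohol beside a free 1,4-hydroxyl, the arrangement that tends to go on to lactol and butenolide.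
- Comparison: this road is about as long and is better in that chirality comes from a catalyst and the ring closure has closer precedent. The chosen plan sets against it a C2 centre that cannot be lost once made, and an aldehyde installed directly with the alcohol masked throughout.

**Alternative 2:** The cuts are C1–aryl and C2–C3, with ring B closed later. Styrenyl boronate **A4** and Grignard reagent **A5** would form a boron ate complex that couples with aryl triflate **A6** under Pd(OAc)2 and a chiral MandyPhos ligand. A 1,2-migration forms C2–C3 as the aryl group is delivered to C1, giving boronate **A7**.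

- Merits: catalyst control of both centres with a stereospecific relative configuration, and modular aryl groups.
- Weak points: β-aryl alkenyl boronates are poor substrates because direct cross-coupling of the styrenyl group competes. The hindered secondary boronate beside a diaryl methine must then be homologated by one carbon and oxidised. Both acetals must be removed and ring B closed by an aldol condensation in the presence of the new hydroxymethyl group.
- Comparison: control of configuration is firmer here than in the chosen plan, which relies on a stoichiometric chiral base for C2 and on equilibration for C1. The price is about three more steps and a ring closure that is not part of the key step.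

**Alternative 3:** The cuts are C3–C4 and C4–C4a. Lactone **A8** would be formylated at C3 with a formate ester and cyclodehydrated with acid onto ring A in the same operation, giving butenolide **A9**.

- Merits: classical, reliable ring closure para to a methoxy group, and a short endgame, since partial reduction of the lactone gives the lactol form of the hydroxy aldehyde and only the sulfonate remains to be removed.
- Weak points: **A8** must already hold both stereocentres, set in an open chain. One is a diaryl methine whose two aryl groups differ only in a protecting group, which is a hard target for asymmetric synthesis and cannot be corrected later. The tosylate is needed only to stop cyclisation onto the wrong ring.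
- Comparison: the ring closure and the endgame are better precedented and shorter than in the chosen plan. The chosen plan sets against this that only one stereocentre needs absolute control, in a small ring from a commercial ketone, and the second is corrected by equilibration.

Key step: step 4

Assumption: the chiral lithium amide is taken to select the enantiotopic methylene of **3** as it does in 3-alkylcyclobutanones, so that the (R,R)-amide leads to the (S)-enol ether; if correlation shows the opposite sense, the (S,S)-amide is used and nothing else changes.

## Route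

Step 1
Reactants: 1 4-bromo-2-methoxyphenol
Product: 2 1-(benzyloxy)-4-bromo-2-methoxybenzene
Conditions: BnBr, K2CO3, DMF, 23 °C
Reagents that add atoms: benzyl bromide, BrCc1ccccc1
Why: Williamson ether synthesis on the phenoxide; the benzyl ether tolerates fluoride, palladium catalysis and POCl3 and is removed at the end together with the alkyl benzyl ether.

Step 2
Reactants: 3 3-[(benzyloxy)methyl]cyclobutan-1-one
Product: 5 (S)-{3-[(benzyloxy)methyl]cyclobut-1-en-1-yl}oxy(trimethyl)silane, via lithium enolate 4 (not isolated)
Conditions: (R,R)-bis(1-phenylethyl)amine, n-BuLi, THF, 0 °C; TMSCl then 3, −100 °C (internal quench); Et3N, pentane, filtration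
Reagents that add atoms: chlorotrimethylsilane, C[Si](C)(C)Cl
Why: Enantioselective deprotonation (desymmetrisation) of a prochiral 3-substituted cyclobutanone by a C2-symmetric chiral lithium amide; the base chooses one of the two enantiotopic α-methylene groups and so fixes the ring stereocentre that becomes C2 of the target, and the internal silyl quench traps enolate 4 before it can self-condense.

Step 3
Reactants: 5 (S)-{3-[(benzyloxy)methyl]cyclobut-1-en-1-yl}oxy(trimethyl)silane; 2 1-(benzyloxy)-4-bromo-2-methoxybenzene
Product: 6 (2S,3S)-2-[4-(benzyloxy)-3-methoxyphenyl]-3-[(benzyloxy)methyl]cyclobutan-1-one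
Conditions: Pd(OAc)2 (3 mol%), P(t-Bu)3 (6 mol%), Bu3SnF, CsF, toluene, 85 °C
Reagents that add atoms: none
Why: Palladium-catalysed α-arylation of a ketone silyl enol ether with an aryl bromide (oxidative addition, fluoride-assisted transfer of the enolate to palladium, reductive elimination); the near-neutral conditions avoid base-induced opening of the cyclobutanone, the aryl group enters anti to the C3 side chain, and the trans isomer is also the thermodynamic one at this epimerisable α-centre, while C3 is untouched.

Step 4
Reactants: 6 (2S,3S)-2-[4-(benzyloxy)-3-methoxyphenyl]-3-[(benzyloxy)methyl]cyclobutan-1-one; 7 4,5-dimethoxy-2-(trimethylsilyl)phenyl trifluoromethanesulfonate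
Product: 12 (3S,4S)-4-[4-(benzyloxy)-3-methoxyphenyl]-3-[(benzyloxy)methyl]-6,7-dimethoxy-3,4-dihydronaphthalen-1(2H)-one, via cesium enolate 8 (not isolated), via 4,5-dimethoxybenzyne 9 (not isolated), via fused benzocyclobutenoxide 10 (not isolated), via cis tetralone 11 (not isolated)
Conditions: CsF (3 equiv), MeCN, 60 °C, 7 added slowly; filtration, solvent exchange; then t-BuOK (0.2 equiv), t-BuOH–THF, 23 °C
Reagents that add atoms: none
Why: Proposed new method: fluoride releases aryne 9 from 7 and reversibly converts 6 into its conjugated enolate 8, which adds to the aryne through the aryl-bearing carbon; the aryl anion then closes onto the cyclobutanone carbonyl to give the fused alkoxide 10, and cleavage of the bond shared by the two four-membered rings gives the six-membered ring as a diaryl carbanion that is also the extended enolate of the new aryl ketone. The closest known reaction types are aryne insertion into the Cα–C(=O) bond of cyclic β-keto esters (acyl-alkylation with ring expansion) and the two-carbon ring expansion of cyclic ketone enolates with arynes through benzocyclobutenoxides; insertion into a cyclobutanone has not been shown. Ring B is thus closed not by a direct cyclisation but by a 4-exo-trig carbonyl addition followed by fragmentation of the bicyclo[2.2.0] alkoxide, driven by release of the strain of both small rings and by the stabilised carbanion. The C3 centre of 6 is β to the carbonyl, is not touched and becomes C2 of the target. The new centre C1 arises on protonation of the planar carbanion and is controlled by C2: whatever kinetic mixture forms, including cis epimer 11, the benzhydrylic hydrogen ortho to the acyl group can be removed again, so the catalytic t-BuOK treatment should drain the material into the trans isomer 12, in which aryl and benzyloxymethyl groups avoid each other. The step needs arylation at the aryl-bearing α-carbon and not at CH2, which the reversible fluoride-mediated enolisation secures by populating the conjugated, more acidic enolate. The aryne is symmetric, so its orientation is irrelevant, and only the wanted fragmentation gives a stabilised carbanion.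

Step 5
Reactants: 12 (3S,4S)-4-[4-(benzyloxy)-3-methoxyphenyl]-3-[(benzyloxy)methyl]-6,7-dimethoxy-3,4-dihydronaphthalen-1(2H)-one
Product: 14 (3R,4S)-4-[4-(benzyloxy)-3-methoxyphenyl]-3-[(benzyloxy)methyl]-1-chloro-6,7-dimethoxy-3,4-dihydronaphthalene-2-carbaldehyde, via chlorovinyl iminium salt 13 (not isolated)
Conditions: POCl3, DMF, 0 → 60 °C; then aq NaOAc, 0 °C
Reagents that add atoms: N,N-dimethylformamide, CN(C)C=O; phosphoryl chloride, O=P(Cl)(Cl)Cl; water, O
Why: Vilsmeier–Haack chloroformylation of an enolisable aryl ketone: the chloroiminium reagent formylates the only α-carbon (C3) and the carbonyl oxygen is exchanged for chloride, giving iminium salt 13, which is hydrolysed to the β-chloro enal; the dialkoxyarenes are not activated enough to be formylated, and neither stereocentre is enolised.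

Step 6
Reactants: 14 (3R,4S)-4-[4-(benzyloxy)-3-methoxyphenyl]-3-[(benzyloxy)methyl]-1-chloro-6,7-dimethoxy-3,4-dihydronaphthalene-2-carbaldehyde
Product: 15 (3R,4S)-4-[4-(benzyloxy)-3-methoxyphenyl]-3-[(benzyloxy)methyl]-6,7-dimethoxy-3,4-dihydronaphthalene-2-carbaldehyde
Conditions: Pd(OAc)2 (5 mol%), PPh3 (15 mol%), HCO2H, Et3N, DMF, 60 °C
Reagents that add atoms: none
Why: Palladium-catalysed transfer hydrodehalogenation: the β-chloro enal behaves as a vinylogous acid chloride toward zerovalent palladium, formate supplies hydride by decarboxylation, and reductive elimination gives the C4–H bond; a homogeneous phosphine-ligated catalyst does not hydrogenolyse benzyl ethers.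

Step 7
Reactants: 15 (3R,4S)-4-[4-(benzyloxy)-3-methoxyphenyl]-3-[(benzyloxy)methyl]-6,7-dimethoxy-3,4-dihydronaphthalene-2-carbaldehyde
Product: 16 (3R,4S)-4-(4-hydroxy-3-methoxyphenyl)-3-(hydroxymethyl)-6,7-dimethoxy-3,4-dihydronaphthalene-2-carbaldehyde
Conditions: BCl3, pentamethylbenzene, CH2Cl2, −78 °C; then MeOH
Reagents that add atoms: none
Why: Lewis-acid debenzylation with a non-basic cation scavenger: BCl3 cleaves the aryl and the primary alkyl benzyl ether at low temperature, pentamethylbenzene traps the benzyl cation so that the electron-rich rings are not benzylated, and the methyl ethers, the enal and both stereocentres are left as they are.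

## Compound list

1 | 4-bromo-2-methoxyphenol | COc1cc(Br)ccc1O | starting material
2 | 1-(benzyloxy)-4-bromo-2-methoxybenzene | COc1cc(Br)ccc1OCc1ccccc1 | intermediate
3 | 3-[(benzyloxy)methyl]cyclobutan-1-one | O=C1CC(COCc2ccccc2)C1 | starting material
4 | lithium (3S)-3-[(benzyloxy)methyl]cyclobut-1-en-1-olate | [Li]OC1=C[C@@H](COCc2ccccc2)C1 | intermediate (not isolated)
5 | (S)-{3-[(benzyloxy)methyl]cyclobut-1-en-1-yl}oxy(trimethyl)silane | C[Si](C)(C)OC1=C[C@@H](COCc2ccccc2)C1 | intermediate
6 | (2S,3S)-2-[4-(benzyloxy)-3-methoxyphenyl]-3-[(benzyloxy)methyl]cyclobutan-1-one (trans) | O=C1C[C@@H]([C@H]1c1ccc(OCc2ccccc2)c(OC)c1)COCc1ccccc1 | intermediate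
7 | 4,5-dimethoxy-2-(trimethylsilyl)phenyl trifluoromethanesulfonate | COc1cc(OS(=O)(=O)C(F)(F)F)c([Si](C)(C)C)cc1OC | starting material
8 | cesium (3S)-2-[4-(benzyloxy)-3-methoxyphenyl]-3-[(benzyloxy)methyl]cyclobut-1-en-1-olate | [Cs+].[O-]C1=C(c2ccc(OCc3ccccc3)c(OC)c2)[C@@H](COCc2ccccc2)C1 | intermediate (not isolated)
9 | 4,5-dimethoxybenzyne (1,2-didehydro-4,5-dimethoxybenzene) | COC1=CC#CC=C1OC | intermediate (not isolated)
10 | cesium alkoxide of the benzocyclobutenol cis-fused across the former C1–C2 bond of 6 (benzo-fused bicyclo[2.2.0]hexane; alkoxide oxygen, pendant aryl group and benzyloxymethyl group on the same face) | [Cs+].[O-][C@]12C[C@H](COCc3ccccc3)[C@@]1(c1ccc(OCc3ccccc3)c(OC)c1)c1cc(OC)c(OC)cc21 | intermediate (not isolated)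
11 | (3S,4R)-4-[4-(benzyloxy)-3-methoxyphenyl]-3-[(benzyloxy)methyl]-6,7-dimethoxy-3,4-dihydronaphthalen-1(2H)-one (cis) | COc1cc([C@@H]2c3cc(OC)c(OC)cc3C(=O)C[C@@H]2COCc4ccccc4)ccc1OCc1ccccc1 | intermediate (not isolated)
12 | (3S,4S)-4-[4-(benzyloxy)-3-methoxyphenyl]-3-[(benzyloxy)methyl]-6,7-dimethoxy-3,4-dihydronaphthalen-1(2H)-one (trans) | COc1cc([C@H]2c3cc(OC)c(OC)cc3C(=O)C[C@@H]2COCc4ccccc4)ccc1OCc1ccccc1 | intermediate
13 | N-({(3R,4S)-4-[4-(benzyloxy)-3-methoxyphenyl]-3-[(benzyloxy)methyl]-1-chloro-6,7-dimethoxy-3,4-dihydronaphthalen-2-yl}methylidene)-N-methylmethanaminium chloride | COc1cc([C@H]2c3cc(OC)c(OC)cc3C(Cl)=C(C=[N+](C)C)[C@@H]2COCc4ccccc4)ccc1OCc1ccccc1.[Cl-] | intermediate (not isolated)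
14 | (3R,4S)-4-[4-(benzyloxy)-3-methoxyphenyl]-3-[(benzyloxy)methyl]-1-chloro-6,7-dimethoxy-3,4-dihydronaphthalene-2-carbaldehyde | COc1cc([C@H]2c3cc(OC)c(OC)cc3C(Cl)=C(C=O)[C@@H]2COCc4ccccc4)ccc1OCc1ccccc1 | intermediate
15 | (3R,4S)-4-[4-(benzyloxy)-3-methoxyphenyl]-3-[(benzyloxy)methyl]-6,7-dimethoxy-3,4-dihydronaphthalene-2-carbaldehyde | COc1cc([C@H]2c3cc(OC)c(OC)cc3C=C(C=O)[C@@H]2COCc4ccccc4)ccc1OCc1ccccc1 | intermediate
16 | (3R,4S)-4-(4-hydroxy-3-methoxyphenyl)-3-(hydroxymethyl)-6,7-dimethoxy-3,4-dihydronaphthalene-2-carbaldehyde | COc1cc([C@H]2c3cc(OC)c(OC)cc3C=C(C=O)[C@@H]2CO)ccc1O | target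

## Step count and risks

Total: 7 steps. Longest linear sequence: 6 steps (from **3** through steps 2–7; the branch from **1** through steps 1 and 3–7 is equally long).

**Step 4 (key step).** Three processes are most likely to intervene:

- The aryl anion may be protonated before the 4-exo closure, giving plain α-arylation, because the closure must build a bicyclo[2.2.0] framework.
- Fluoride or adventitious hydroxide may add to the strained α-aryl ketone and cleave it in a Haller–Bauer-type opening before it enolises.
- Convergence at C1 in the base treatment may be incomplete.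

The fallback forms the same two bonds one at a time by known chemistry, setting out from **6**. (3,4-Dimethoxyphenyl)cerium dichloride (from 4-bromo-1,2-dimethoxybenzene, n-BuLi and CeCl3, chosen for its low basicity) adds to the ketone anti to the neighbouring aryl group. This gives (1S,2S,3S)-2-[4-(benzyloxy)-3-methoxyphenyl]-3-[(benzyloxy)methyl]-1-(3,4-dimethoxyphenyl)cyclobutan-1-ol F1 and forms C4a–C4. Oxidative ring expansion of this 1-arylcyclobutanol (AgNO3 as catalyst, K2S2O8, CH2Cl2–water) then proceeds through the alkoxy radical. β-Scission occurs toward the benzylic radical at the aryl-bearing carbon, which attacks the dimethoxyphenyl ketone ring at the free ortho position para to a methoxy group, and rearomatisation follows. This forms C8a–C1 and, after the same catalytic t-BuOK equilibration, returns to the route at **12**.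

**Step 2.** Discrimination between the enantiotopic methylene groups may be poor, because the benzyloxymethyl oxygen can bind lithium and change the aggregate. The cyclobutenyl silyl ether may also hydrolyse back to achiral **3** during handling.

The fallback replaces enantiotopic deprotonation by a chiral-auxiliary keteniminium [2+2] cycloaddition and sets out from **2**.

- trans-2,5-Dimethylpyrrolidine (whichever enantiomer leads to (2S,3S)-**6**, as correlation dictates) is acetylated to 1-(trans-2,5-dimethylpyrrolidin-1-yl)ethan-1-one F2.
- The zinc enolate of F2 (s-BuLi, ZnCl2) is arylated with **2** under palladium catalysis to give 2-[4-(benzyloxy)-3-methoxyphenyl]-1-(trans-2,5-dimethylpyrrolidin-1-yl)ethan-1-one F3.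
- Tf2O and 2,4,6-trimethylpyridine convert F3 into its keteniminium salt, which adds to allyl benzyl ether. The substituted alkene carbon bonds to the aryl-bearing carbon, giving 1-{(2S,3S)-2-[4-(benzyloxy)-3-methoxyphenyl]-3-[(benzyloxy)methyl]cyclobutylidene}-trans-2,5-dimethylpyrrolidin-1-ium trifluoromethanesulfonate F4.
- Aqueous NaHCO3 hydrolysis, with epimerisation of the α-centre to trans, returns to the route at **6** and bypasses **5**.

**Step 3.** Transfer of the strained enolate to palladium may be slow, so that protodesilylation back to **3** wins. The more acidic product may be arylated a second time, or the cyclobutanone may open under fluoride at 85 °C.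

The fallback turns the aryl partner into an electrophilic trivalent-iodine reagent and needs no palladium.

- Bromide **2** undergoes bromine–lithium exchange (n-BuLi) and borylation (B(Oi-Pr)3, acid work-up) to give [4-(benzyloxy)-3-methoxyphenyl]boronic acid F5.
- F5 reacts with (diacetoxyiodo)mesitylene and BF3·OEt2 to give [4-(benzyloxy)-3-methoxyphenyl](2,4,6-trimethylphenyl)iodonium tetrafluoroborate F6, in which mesityl is the ligand that is not transferred.
- Copper-catalysed arylation of silyl enol ether **5** with F6 (Cu(OTf)2 as catalyst, CH2Cl2, 23 °C) returns to the route at **6**.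

**Step 6.** The palladium hydride may reduce the enal in conjugate fashion, oxidative addition into the hindered tetrasubstituted vinyl chloride may be slow, or the dihydronaphthalene may be dehydrogenated to the naphthalene.

The fallback avoids chlorine altogether and sets out from **12**.

- NaBH4 reduction gives (3S,4S)-4-[4-(benzyloxy)-3-methoxyphenyl]-3-[(benzyloxy)methyl]-6,7-dimethoxy-1,2,3,4-tetrahydronaphthalen-1-ol F7 as a mixture of carbinol epimers.
- Acid-catalysed dehydration (p-TsOH, toluene) through the para-methoxy-stabilised benzylic cation gives (1S,2S)-1-[4-(benzyloxy)-3-methoxyphenyl]-2-[(benzyloxy)methyl]-6,7-dimethoxy-1,2-dihydronaphthalene F8.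
- Vilsmeier–Haack formylation of this electron-rich styrene (POCl3, DMF, then aqueous NaOAc) attacks the β-carbon C3 and, after loss of a proton and hydrolysis, returns to the route at **15**.

## Further compounds

F1 | step 4 | (1S,2S,3S)-2-[4-(benzyloxy)-3-methoxyphenyl]-3-[(benzyloxy)methyl]-1-(3,4-dimethoxyphenyl)cyclobutan-1-ol | O[C@@]1(c2ccc(OC)c(OC)c2)C[C@@H]([C@H]1c1ccc(OCc2ccccc2)c(OC)c1)COCc1ccccc1
F2 | step 2 | 1-(trans-2,5-dimethylpyrrolidin-1-yl)ethan-1-one (one enantiomer; the SMILES of F2–F4 omit the stereocentres of the auxiliary) | CC(=O)N1C(C)CCC1C
F3 | step 2 | 2-[4-(benzyloxy)-3-methoxyphenyl]-1-(trans-2,5-dimethylpyrrolidin-1-yl)ethan-1-one | COc1cc(CC(=O)N2C(C)CCC2C)ccc1OCc1ccccc1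
F4 | step 2 | 1-{(2S,3S)-2-[4-(benzyloxy)-3-methoxyphenyl]-3-[(benzyloxy)methyl]cyclobutylidene}-trans-2,5-dimethylpyrrolidin-1-ium trifluoromethanesulfonate | CC1CCC(C)[N+]1=C1C[C@H](COCc2ccccc2)[C@H]1c1ccc(OCc2ccccc2)c(OC)c1.[O-]S(=O)(=O)C(F)(F)F
F5 | step 3 | [4-(benzyloxy)-3-methoxyphenyl]boronic acid | COc1cc(B(O)O)ccc1OCc1ccccc1
F6 | step 3 | [4-(benzyloxy)-3-methoxyphenyl](2,4,6-trimethylphenyl)iodonium tetrafluoroborate | COc1cc([I+]c2c(C)cc(C)cc2C)ccc1OCc1ccccc1.F[B-](F)(F)F
F7 | step 6 | (3S,4S)-4-[4-(benzyloxy)-3-methoxyphenyl]-3-[(benzyloxy)methyl]-6,7-dimethoxy-1,2,3,4-tetrahydronaphthalen-1-ol (mixture of C1 epimers) | COc1cc([C@H]2c3cc(OC)c(OC)cc3C(O)C[C@@H]2COCc4ccccc4)ccc1OCc1ccccc1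
F8 | step 6 | (1S,2S)-1-[4-(benzyloxy)-3-methoxyphenyl]-2-[(benzyloxy)methyl]-6,7-dimethoxy-1,2-dihydronaphthalene | COc1cc([C@H]2c3cc(OC)c(OC)cc3C=C[C@@H]2COCc4ccccc4)ccc1OCc1ccccc1
A1 | alternative 1 | dimethyl (2E)-2-({2-[(4-hydroxy-3-methoxyphenyl)(4-methylbenzenesulfonyl)methyl]-4,5-dimethoxyphenyl}methylidene)butanedioate | COC(=O)C/C(C(=O)OC)=C\c1cc(OC)c(OC)cc1C(c1ccc(O)c(OC)c1)S(=O)(=O)c1ccc(C)cc1
A2 | alternative 1 | dimethyl (2E)-2-({4,5-dimethoxy-2-[(3-methoxy-4-oxocyclohexa-2,5-dien-1-ylidene)methyl]phenyl}methylidene)butanedioate | COC(=O)C/C(C(=O)OC)=C\c1cc(OC)c(OC)cc1C=C1C=CC(=O)C(OC)=C1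
A3 | alternative 1 | dimethyl (1S,2R)-1-(4-hydroxy-3-methoxyphenyl)-6,7-dimethoxy-1,2-dihydronaphthalene-2,3-dicarboxylate | COc1cc([C@H]2c3cc(OC)c(OC)cc3C=C(C(=O)OC)[C@@H]2C(=O)OC)ccc1O
A4 | alternative 2 | 2-{(E)-2-[2-(1,3-dioxolan-2-yl)-4,5-dimethoxyphenyl]ethenyl}-4,4,5,5-tetramethyl-1,3,2-dioxaborolane | COc1cc(/C=C/B2OC(C)(C)C(C)(C)O2)c(C3OCCO3)cc1OC
A5 | alternative 2 | (1,3-dioxolan-2-ylmethyl)magnesium bromide | Br[Mg]CC1OCCO1
A6 | alternative 2 | 4-(benzyloxy)-3-methoxyphenyl trifluoromethanesulfonate | COc1cc(OS(=O)(=O)C(F)(F)F)ccc1OCc1ccccc1
A7 | alternative 2 | 2-{(1S,2S)-1-[4-(benzyloxy)-3-methoxyphenyl]-1-[2-(1,3-dioxolan-2-yl)-4,5-dimethoxyphenyl]-3-(1,3-dioxolan-2-yl)propan-2-yl}-4,4,5,5-tetramethyl-1,3,2-dioxaborolane | COc1cc([C@H]([C@H](CC2OCCO2)B3OC(C)(C)C(C)(C)O3)c4cc(OC)c(OC)cc4C5OCCO5)ccc1OCc1ccccc1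
A8 | alternative 3 | (4S)-4-{(R)-(3,4-dimethoxyphenyl)[3-methoxy-4-(4-methylbenzenesulfonyloxy)phenyl]methyl}dihydrofuran-2(3H)-one | COc1cc([C@@H](c2ccc(OC)c(OC)c2)[C@H]2COC(=O)C2)ccc1OS(=O)(=O)c1ccc(C)cc1
A9 | alternative 3 | (3aR,4S)-6,7-dimethoxy-4-[3-methoxy-4-(4-methylbenzenesulfonyloxy)phenyl]-3a,4-dihydronaphtho[2,3-c]furan-1(3H)-one | COc1cc([C@H]2c3cc(OC)c(OC)cc3C=C4C(=O)OC[C@H]24)ccc1OS(=O)(=O)c1ccc(C)cc1
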